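The bromocyclopentane ring (C1'–C5') is not closed as a five-membered ring: it arises by Meinwald ring contraction of a 1-methylcyclohexene oxide. The step exploits the quaternary C1' flanked by gem-dimethyl C2' and bound to enone carbon C3 of ring A: in one operation a ring CH2 shifts anti to the oxirane oxygen, fixing C1' relative to the C3' oxygen, and the extruded carbon appears as the formyl group that becomes C3. The precursor is a silyloxy trimethylcyclohexene oxide made from (S)-3-hydroxy-2,2-dimethylcyclohexanone. The derived alkyne adds to a carvone-based ring B ketone; iodoalkene formation, lactonisation, double Appel bromination, anionic closure of ring A and oxymercuration complete the route.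

Key step: step 5

Remark: locants are those of the target's naphthalen-2(1H)-one core (C1–C8a; ring A = C1–C4, C4a, C8a; ring B = C4a–C8a; β = face of the C8a methyl) and of the cyclopentyl group (C1'–C5', C1' bound to C3); (S)-3-hydroxy-2,2-dimethylcyclohexan-1-one (also made by yeast reduction of 2,2-dimethylcyclohexane-1,3-dione) and (R)-(−)-carvone are assumed to be commercially available.

Step 1
Reactants: 1 (S)-3-hydroxy-2,2-dimethylcyclohexan-1-one
Product: 2 (S)-3-[(tert-butyldimethylsilyl)oxy]-2,2-dimethylcyclohexan-1-one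
Conditions: TBSOTf, 2,6-lutidine, CH2Cl2, 0 °C
Reagents that add atoms: tert-butyldimethylsilyl trifluoromethanesulfonate, CC(C)(C)[Si](C)(C)OS(=O)(=O)C(F)(F)F
Why: Silyl ether formation with the silyl triflate is the standard protection of a hindered secondary alcohol and leaves the stereocentre untouched.

Step 2
Reactants: 2 (S)-3-[(tert-butyldimethylsilyl)oxy]-2,2-dimethylcyclohexan-1-one
Product: 4 (S)-5-[(tert-butyldimethylsilyl)oxy]-6,6-dimethylcyclohex-1-en-1-yl trifluoromethanesulfonate, via potassium enolate 3 (not isolated)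
Conditions: KN(SiMe3)2, THF, −78 °C; then PhNTf2, −78 → 0 °C
Reagents that add atoms: N-phenylbis(trifluoromethanesulfonimide), O=S(=O)(N(c1ccccc1)S(=O)(=O)C(F)(F)F)C(F)(F)F
Why: The ketone can enolise only toward C6, so O-sulfonylation of the potassium enolate with PhNTf2 (enol triflate formation) should give one regioisomer.

Step 3
Reactants: 4 (S)-5-[(tert-butyldimethylsilyl)oxy]-6,6-dimethylcyclohex-1-en-1-yl trifluoromethanesulfonate
Product: 5 tert-butyldimethyl{[(1S)-2,2,3-trimethylcyclohex-3-en-1-yl]oxy}silane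
Conditions: MeMgBr, Fe(acac)3 (5 mol%), THF/NMP, −30 → 0 °C
Reagents that add atoms: methylmagnesium bromide, C[Mg]Br
Why: Iron-catalysed Kumada-type cross-coupling of the alkenyl triflate with MeMgBr replaces OTf by methyl and fixes the position of the trisubstituted alkene.

Step 4
Reactants: 5 tert-butyldimethyl{[(1S)-2,2,3-trimethylcyclohex-3-en-1-yl]oxy}silane
Product: 6 tert-butyldimethyl{[(1R,3S,6S)-1,2,2-trimethyl-7-oxabicyclo[4.1.0]heptan-3-yl]oxy}silane (oxirane trans to OTBS)
Conditions: mCPBA, NaHCO3, CH2Cl2, 0 °C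
Reagents that add atoms: 3-chloroperbenzoic acid, OOC(=O)c1cccc(Cl)c1
Why: Prilezhaev epoxidation; the peracid should attack the face opposite to the pseudoaxial allylic methyl group, which lies on the side of the equatorial OTBS group, so the oxirane (C1 and C6) forms trans to OTBS.

Step 5
Reactants: 6 tert-butyldimethyl{[(1R,3S,6S)-1,2,2-trimethyl-7-oxabicyclo[4.1.0]heptan-3-yl]oxy}silane
Product: 7 (1S,3S)-3-[(tert-butyldimethylsilyl)oxy]-1,2,2-trimethylcyclopentane-1-carbaldehyde (formyl trans to OTBS)
Conditions: MeAl(OAr)2 (Ar = 4-bromo-2,6-di-tert-butylphenyl, 20 mol%), CH2Cl2, −78 → −20 °C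
Reagents that add atoms: none
Why: Coordination of the bulky aluminium phenoxide to the oxirane oxygen weakens the tertiary C1–O bond, and the ring methylene C5 migrates from C6 to C1 anti to the departing oxygen while C6 becomes the formyl carbon (Meinwald rearrangement, a semipinacol 1,2-shift). The closest known reaction type is the ring contraction of 1-methylcyclohexene oxides to 1-methylcyclopentanecarbaldehydes promoted by aluminium and boron reagents. The five-membered ring is not formed by a ring closure in the usual sense: the six-membered ring contracts through the three-centre transition state of a suprafacial 1,2-alkyl shift. The shift inverts the migration terminus, so the new quaternary centre C1' is dictated by the oxirane configuration (formyl on the former oxygen face, hence trans to OTBS), and C3' is not touched. The step needs alkyl shift to win over hydride shift (which would give a cyclohexanone) and over methyl shift from the neighbouring CMe2; the bulky non-nucleophilic aluminium reagent at low temperature and the carbonyl-forming driving force should secure this.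

Step 6
Reactants: 7 (1S,3S)-3-[(tert-butyldimethylsilyl)oxy]-1,2,2-trimethylcyclopentane-1-carbaldehyde
Product: 8 tert-butyl{[(1S,3R)-3-ethynyl-2,2,3-trimethylcyclopentyl]oxy}dimethylsilane
Conditions: dimethyl (1-diazo-2-oxopropyl)phosphonate, K2CO3, MeOH, 0 °C → rt
Reagents that add atoms: dimethyl (1-diazo-2-oxopropyl)phosphonate, COP(=O)(OC)C(=[N+]=[N-])C(C)=O
Why: Seyferth–Gilbert homologation with the Ohira–Bestmann reagent converts the non-enolisable aldehyde into the terminal alkyne without touching the stereocentres.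

Step 7
Reactants: 9 (R)-(−)-carvone
Product: 11 (1R)-4-methyl-5-oxocyclohex-3-en-1-yl acetate, via α-methoxy hydroperoxide 10 (not isolated)
Conditions: O3, CH2Cl2/MeOH, −78 °C; then Ac2O, Et3N, DMAP (cat.), 0 °C → rt
Reagents that add atoms: ozone, [O-][O+]=O; methanol, CO
Why: Ozonolysis of the 1,1-disubstituted alkene in methanol gives the α-methoxy hydroperoxide, whose peracetate undergoes Criegee rearrangement with retention at the migrating ring carbon, while the electron-poor enone alkene should survive.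

Step 8
Reactants: 11 (1R)-4-methyl-5-oxocyclohex-3-en-1-yl acetate
Product: 12 (5R)-5-hydroxy-2-methylcyclohex-2-en-1-one
Conditions: K2CO3 (cat.), MeOH, 0 °C
Reagents that add atoms: none
Why: Base-catalysed transesterification (methanolysis) of the acetate at low temperature should free the alcohol without β-elimination.

Step 9
Reactants: 12 (5R)-5-hydroxy-2-methylcyclohex-2-en-1-one
Product: 13 (5R)-5-[(tert-butyldimethylsilyl)oxy]-2-methylcyclohex-2-en-1-one
Conditions: TBSCl, imidazole, DMF, rt
Reagents that add atoms: tert-butyldimethylsilyl chloride, CC(C)(C)[Si](C)(C)Cl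
Why: Standard silyl ether formation at the secondary alcohol.

Step 10
Reactants: 13 (5R)-5-[(tert-butyldimethylsilyl)oxy]-2-methylcyclohex-2-en-1-one
Product: 15 (5R,6S)-6-allyl-5-[(tert-butyldimethylsilyl)oxy]-2-methylcyclohex-2-en-1-one, via lithium enolate 14 (not isolated)
Conditions: LiN(iPr)2, THF, −78 °C; then allyl bromide, DMPU, −78 → −40 °C
Reagents that add atoms: allyl bromide, C=CCBr
Why: Kinetic α'-enolate alkylation; allyl bromide should enter anti to the neighbouring OTBS group (this centre is set again in step 11).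

Step 11
Reactants: 15 (5R,6S)-6-allyl-5-[(tert-butyldimethylsilyl)oxy]-2-methylcyclohex-2-en-1-one
Product: 17 (5R,6R)-6-allyl-5-[(tert-butyldimethylsilyl)oxy]-2,6-dimethylcyclohex-2-en-1-one, via lithium enolate 16 (not isolated)
Conditions: LiN(iPr)2, THF, −78 °C; then MeI, DMPU, −78 → −20 °C
Reagents that add atoms: iodomethane, IC
Why: A second enolate alkylation builds the quaternary centre (future C8a); iodomethane should approach the tetrasubstituted enolate anti to the adjacent OTBS group, leaving methyl trans and the allyl arm cis to OTBS.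

Step 12
Reactants: 17 (5R,6R)-6-allyl-5-[(tert-butyldimethylsilyl)oxy]-2,6-dimethylcyclohex-2-en-1-one
Product: 19 methyl 2-[(1R,6R)-6-[(tert-butyldimethylsilyl)oxy]-1,3-dimethyl-2-oxocyclohex-3-en-1-yl]acetate, via methoxy hydroperoxide 18 (not isolated)
Conditions: O3, NaHCO3, CH2Cl2/MeOH, −78 °C; then Ac2O, Et3N, 0 °C → rt
Reagents that add atoms: ozone, [O-][O+]=O; methanol, CO
Why: Ozonolysis of the monosubstituted alkene in methanol and dehydration of the methoxy hydroperoxide through its peracetate (Criegee-type fragmentation) should give the methyl ester without touching the conjugated alkene.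

Step 13
Reactants: 8 tert-butyl{[(1S,3R)-3-ethynyl-2,2,3-trimethylcyclopentyl]oxy}dimethylsilane; 19 methyl 2-[(1R,6R)-6-[(tert-butyldimethylsilyl)oxy]-1,3-dimethyl-2-oxocyclohex-3-en-1-yl]acetate
Product: 22 methyl 2-[(1R,2R,6R)-6-[(tert-butyldimethylsilyl)oxy]-2-hydroxy-1,3-dimethyl-2-({(1R,3S)-3-[(tert-butyldimethylsilyl)oxy]-1,2,2-trimethylcyclopentyl}ethynyl)cyclohex-3-en-1-yl]acetate (tertiary OH cis to the CH2CO2Me arm and to OTBS, alkyne cis to the ring methyl), via lithium acetylide 20 (not isolated), via dichlorocerium acetylide 21 (not isolated)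
Conditions: 8, n-BuLi, THF, −78 °C; CeCl3, −78 °C; then 19, −78 °C; aq NH4Cl
Reagents that add atoms: none
Why: 1,2-Addition of an alkynylcerium reagent to the enone carbonyl (ketone before ester); in the half-chair with OTBS and methyl equatorial the CH2CO2Me arm is axial, so attack anti to it should place the alkyne cis to the future C8a methyl and the C4a hydroxyl trans to it.

Step 14
Reactants: 22 propargylic alcohol methyl ester (as named in step 13)
Product: 24 (Z)-iodoalkene diol: the alkyne of 22 converted into C3(iodo)=C4H with iodine cis to the carbinol carbon C4a, and CO2Me reduced to CH2OH, via cyclic alkenylaluminate 23 (not isolated)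
Conditions: NaAlH2(OCH2CH2OMe)2, THF, 0 → 40 °C; then I2, −78 → 0 °C
Reagents that add atoms: iodine, [I][I]
Why: Hydroxyl-directed trans-hydroalumination of the propargylic alcohol (hydride to C4, aluminium to C3 in a five-membered alkoxyaluminate) followed by iodinolysis with retention should give the (Z)-iodoalkene, and the same hydride reduces the ester to the primary alcohol.

Step 15
Reactants: 24 (Z)-iodoalkene diol
Product: 26 iodo γ-lactone: cis-fused five-membered lactone C4a–O–C(=O)–CH2–C8a, other groups as in 24, via lactol 25 (not isolated)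
Conditions: TEMPO (20 mol%), PhI(OAc)2, CH2Cl2, rt
Reagents that add atoms: none
Why: Oxoammonium (TEMPO) oxidation is selective for the primary alcohol; the aldehyde is trapped by the tertiary hydroxyl as a lactol that is oxidised on to the γ-lactone (oxidative lactonisation), which also masks the tertiary bis-allylic alcohol.

Step 16
Reactants: 26 iodo γ-lactone
Product: 27 dihydroxy iodo lactone (free secondary alcohols at C3' and C8)
Conditions: HF·pyridine, pyridine, THF, 0 °C → rt
Reagents that add atoms: none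
Why: Fluoride-mediated desilylation of both secondary silyl ethers under buffered conditions that should leave the lactone and the iodoalkene intact.

Step 17
Reactants: 27 dihydroxy iodo lactone
Product: 28 dibromo iodo lactone (C3' and C8 bromides, both inverted: C3' R and C8 S as in the target)
Conditions: CBr4, P(n-C8H17)3, toluene, 70 °C
Reagents that add atoms: tetrabromomethane, BrC(Br)(Br)Br
Why: Twofold Appel reaction: each alkoxyphosphonium ion is displaced by bromide in an SN2 step with inversion; the electron-rich trialkylphosphine and heating are the conditions suited to neopentyl-type secondary alcohols.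

Step 18
Reactants: 28 dibromo iodo lactone
Product: 30 (4aS,8S,8aS)-8-bromo-3-[(1R,3R)-3-bromo-1,2,2-trimethylcyclopentyl]-4a-hydroxy-5,8a-dimethyl-4a,7,8,8a-tetrahydronaphthalen-2(1H)-one, via alkenylmagnesium chloride 29 (not isolated)
Conditions: i-PrMgCl·LiCl, THF, −20 °C → rt; aq NH4Cl
Reagents that add atoms: none
Why: Iodine–magnesium exchange gives the alkenylmagnesium species, which attacks the lactone carbonyl intramolecularly (Parham-type anionic cyclisation closing six-membered ring A); collapse of the bridged hemiketal alkoxide releases the C2 ketone and the C4a alkoxide, and secondary alkyl bromides should be inert to this exchange reagent.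

Step 19
Reactants: 30 hydroxy dienone (as named in step 18)
Product: 32 (4aR,5R,8S,8aS)-8-bromo-3-[(1R,3R)-3-bromo-1,2,2-trimethylcyclopentyl]-4a,5-dihydroxy-5,8a-dimethyl-4a,5,6,7,8,8a-hexahydronaphthalen-2(1H)-one, via organomercurial 31 (not isolated)
Conditions: Hg(OAc)2, THF/H2O, rt; then NaBH4, aq NaOH, 0 °C
Reagents that add atoms: water, O
Why: Oxymercuration–demercuration: Markovnikov anti addition with mercury on the α face at C6 (anti to the C8a methyl, syn to the C4a hydroxyl) and water entering C5 axially from the β face should give the trans-diaxial 4a,5-diol, and the hindered enone should survive a brief NaBH4 treatment at 0 °C.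

Compound list

1 | (S)-3-hydroxy-2,2-dimethylcyclohexan-1-one | CC1(C)[C@@H](O)CCCC1=O | starting material
2 | (S)-3-[(tert-butyldimethylsilyl)oxy]-2,2-dimethylcyclohexan-1-one | CC1(C)[C@@H](O[Si](C)(C)C(C)(C)C)CCCC1=O | intermediate
3 | potassium enolate of 2 | CC1(C)[C@@H](O[Si](C)(C)C(C)(C)C)CCC=C1[O-].[K+] | intermediate (not isolated)
4 | (S)-5-[(tert-butyldimethylsilyl)oxy]-6,6-dimethylcyclohex-1-en-1-yl trifluoromethanesulfonate | CC1(C)[C@@H](O[Si](C)(C)C(C)(C)C)CCC=C1OS(=O)(=O)C(F)(F)F | intermediate
5 | tert-butyldimethyl{[(1S)-2,2,3-trimethylcyclohex-3-en-1-yl]oxy}silane | CC1(C)[C@@H](O[Si](C)(C)C(C)(C)C)CCC=C1C | intermediate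
6 | tert-butyldimethyl{[(1R,3S,6S)-1,2,2-trimethyl-7-oxabicyclo[4.1.0]heptan-3-yl]oxy}silane | CC1(C)[C@@H](O[Si](C)(C)C(C)(C)C)CC[C@@H]2O[C@]12C | intermediate
7 | (1S,3S)-3-[(tert-butyldimethylsilyl)oxy]-1,2,2-trimethylcyclopentane-1-carbaldehyde | CC1(C)[C@@H](O[Si](C)(C)C(C)(C)C)CC[C@]1(C)C=O | intermediate
8 | tert-butyl{[(1S,3R)-3-ethynyl-2,2,3-trimethylcyclopentyl]oxy}dimethylsilane | CC1(C)[C@@H](O[Si](C)(C)C(C)(C)C)CC[C@]1(C)C#C | intermediate
9 | (R)-(−)-carvone | CC1=CC[C@@H](C(C)=C)CC1=O | starting material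
10 | α-methoxy hydroperoxide from carvone (side chain C(CH3)(OCH3)OOH) | CC1=CC[C@@H](C(C)(OC)OO)CC1=O | intermediate (not isolated)
11 | (1R)-4-methyl-5-oxocyclohex-3-en-1-yl acetate | CC1=CC[C@@H](OC(C)=O)CC1=O | intermediate
12 | (5R)-5-hydroxy-2-methylcyclohex-2-en-1-one | CC1=CC[C@@H](O)CC1=O | intermediate
13 | (5R)-5-[(tert-butyldimethylsilyl)oxy]-2-methylcyclohex-2-en-1-one | CC1=CC[C@@H](O[Si](C)(C)C(C)(C)C)CC1=O | intermediate
14 | lithium cross-conjugated enolate of 13 | CC1=CC[C@@H](O[Si](C)(C)C(C)(C)C)C=C1[O-].[Li+] | intermediate (not isolated)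
15 | (5R,6S)-6-allyl-5-[(tert-butyldimethylsilyl)oxy]-2-methylcyclohex-2-en-1-one | CC1=CC[C@@H](O[Si](C)(C)C(C)(C)C)[C@H](CC=C)C1=O | intermediate
16 | lithium enolate of 15 | CC1=CC[C@@H](O[Si](C)(C)C(C)(C)C)C(CC=C)=C1[O-].[Li+] | intermediate (not isolated)
17 | (5R,6R)-6-allyl-5-[(tert-butyldimethylsilyl)oxy]-2,6-dimethylcyclohex-2-en-1-one | CC1=CC[C@@H](O[Si](C)(C)C(C)(C)C)[C@@](C)(CC=C)C1=O | intermediate
18 | methoxy hydroperoxide from 17 (side chain CH2CH(OCH3)OOH) | CC1=CC[C@@H](O[Si](C)(C)C(C)(C)C)[C@@](C)(CC(OC)OO)C1=O | intermediate (not isolated)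
19 | methyl 2-[(1R,6R)-6-[(tert-butyldimethylsilyl)oxy]-1,3-dimethyl-2-oxocyclohex-3-en-1-yl]acetate | CC1=CC[C@@H](O[Si](C)(C)C(C)(C)C)[C@@](C)(CC(=O)OC)C1=O | intermediate
20 | lithium acetylide of 8 | CC1(C)[C@@H](O[Si](C)(C)C(C)(C)C)CC[C@]1(C)C#[C-].[Li+] | intermediate (not isolated)
21 | dichlorocerium acetylide of 8 | CC1(C)[C@@H](O[Si](C)(C)C(C)(C)C)CC[C@]1(C)C#C[Ce](Cl)Cl | intermediate (not isolated)
22 | methyl 2-[(1R,2R,6R)-6-[(tert-butyldimethylsilyl)oxy]-2-hydroxy-1,3-dimethyl-2-({(1R,3S)-3-[(tert-butyldimethylsilyl)oxy]-1,2,2-trimethylcyclopentyl}ethynyl)cyclohex-3-en-1-yl]acetate | CC1(C)[C@@H](O[Si](C)(C)C(C)(C)C)CC[C@]1(C)C#C[C@]2(O)C(C)=CC[C@@H](O[Si](C)(C)C(C)(C)C)[C@@]2(C)CC(=O)OC | intermediate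
23 | cyclic alkenylaluminate from 22 (five-membered C3–Al–O–C4a ring, primary alkoxide as sodium salt) | CC1(C)[C@@H](O[Si](C)(C)C(C)(C)C)CC[C@]1(C)C2=C[C@]3(O[Al-]2(OCCOC)OCCOC)C(C)=CC[C@@H](O[Si](C)(C)C(C)(C)C)[C@@]3(C)CC[O-].[Na+].[Na+] | intermediate (not isolated)
24 | (Z)-iodoalkene diol (iodine on C3, cis to C4a; tertiary C4a–OH; 2-hydroxyethyl arm on C8a; both OTBS groups retained) | CC1(C)[C@@H](O[Si](C)(C)C(C)(C)C)CC[C@]1(C)/C(I)=C/[C@]2(O)C(C)=CC[C@@H](O[Si](C)(C)C(C)(C)C)[C@@]2(C)CCO | intermediate
25 | lactol from 24 (2-hydroxytetrahydrofuran spanning C4a–O and C8a–CH2) | CC1(C)[C@@H](O[Si](C)(C)C(C)(C)C)CC[C@]1(C)/C(I)=C/[C@]2(OC(O)C3)C(C)=CC[C@@H](O[Si](C)(C)C(C)(C)C)[C@]23C | intermediate (not isolated)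
26 | iodo γ-lactone (cis-fused lactone C4a–O–C(=O)–CH2–C8a; both OTBS groups retained) | CC1(C)[C@@H](O[Si](C)(C)C(C)(C)C)CC[C@]1(C)/C(I)=C/[C@]2(OC(=O)C3)C(C)=CC[C@@H](O[Si](C)(C)C(C)(C)C)[C@]23C | intermediate
27 | dihydroxy iodo lactone (free C3'–OH and C8–OH) | CC1(C)[C@@H](O)CC[C@]1(C)/C(I)=C/[C@]2(OC(=O)C3)C(C)=CC[C@@H](O)[C@]23C | intermediate
28 | dibromo iodo lactone (C3' and C8 bromides with target configuration) | CC1(C)[C@H](Br)CC[C@]1(C)/C(I)=C/[C@]2(OC(=O)C3)C(C)=CC[C@H](Br)[C@]23C | intermediate
29 | alkenylmagnesium chloride from 28 | CC1(C)[C@H](Br)CC[C@]1(C)/C([Mg]Cl)=C/[C@]2(OC(=O)C3)C(C)=CC[C@H](Br)[C@]23C | intermediate (not isolated)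
30 | (4aS,8S,8aS)-8-bromo-3-[(1R,3R)-3-bromo-1,2,2-trimethylcyclopentyl]-4a-hydroxy-5,8a-dimethyl-4a,7,8,8a-tetrahydronaphthalen-2(1H)-one | CC1(C)[C@H](Br)CC[C@]1(C)C1=C[C@]2(O)C(C)=CC[C@H](Br)[C@@]2(C)CC1=O | intermediate
31 | organomercurial from 30 (C5–OH β, C6–HgOAc α) | CC1(C)[C@H](Br)CC[C@]1(C)C1=C[C@]2(O)[C@](C)(O)[C@@H]([Hg]OC(C)=O)C[C@H](Br)[C@@]2(C)CC1=O | intermediate (not isolated)
32 | (4aR,5R,8S,8aS)-8-bromo-3-[(1R,3R)-3-bromo-1,2,2-trimethylcyclopentyl]-4a,5-dihydroxy-5,8a-dimethyl-4a,5,6,7,8,8a-hexahydronaphthalen-2(1H)-one | CC1(C)[C@H](Br)CC[C@]1(C)C1=C[C@]2(O)[C@](C)(O)CC[C@H](Br)[C@@]2(C)CC1=O | target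

Total step count: 19. Longest linear sequence: 13 steps (steps 1–6 then 13–19; the ring B branch, steps 7–12 then 13–19, is equally long).

Steps most likely to fail

Step 17. Substitution at two neopentyl-type carbinols may be slow, and the alkoxyphosphonium ions may instead ionise, leading to 1,2-methyl or ring-bond shifts or to elimination, or only one centre may react. The fallback separates activation from displacement. It sets out from 27: Tf2O and pyridine in CH2Cl2 at −20 °C should give the bis(trifluoromethanesulfonate) of diol 27 F6, and treatment with Bu4NBr in toluene at rt to 50 °C should displace both sulfonates with inversion, coming back to the route at 28.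

Step 18. Iodine–magnesium exchange at the hindered trisubstituted iodoalkene may be sluggish, the alkenylmagnesium species may be protonated before it cyclises, or base-induced elimination may occur at the secondary bromides. The fallback closes ring A at the aldehyde oxidation level. It sets out from 28: i-Bu2AlH in CH2Cl2 at −78 °C should reduce the lactone to the lactol from 28 F7. Its open hydroxy aldehyde form should undergo an intramolecular Nozaki–Hiyama–Kishi reaction (CrCl2, NiCl2 cat., DMSO) to the C2 allylic alcohol of the hydroxy diene F8. MnO2 in CH2Cl2 should oxidise the secondary allylic alcohol only, coming back to the route at 30.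

Step 5. Hydride shift may compete with ring-bond migration and give a cyclohexanone, and a longer-lived cation may lose the stereochemical relay or undergo methyl shift. The fallback uses an oxirane without hydrogen on either carbon, for which both ionisation modes lead to the same ring-contracted ketone. It sets out from 2:
- LiN(iPr)2 then MeI should give (3S)-3-[(tert-butyldimethylsilyl)oxy]-2,2,6-trimethylcyclohexan-1-one F1.
- KN(SiMe3)2 and PhNTf2 should give the enol triflate (5S)-5-[(tert-butyldimethylsilyl)oxy]-2,6,6-trimethylcyclohex-1-en-1-yl trifluoromethanesulfonate F2.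
- MeMgBr with Fe(acac)3 should give the tetrasubstituted alkene tert-butyldimethyl{[(1S)-2,2,3,4-tetramethylcyclohex-3-en-1-yl]oxy}silane F3.
- mCPBA should give the oxirane trans to OTBS, tert-butyldimethyl{[1,2,2,6-tetramethyl-7-oxabicyclo[4.1.0]heptan-3-yl]oxy}silane F4.
- BF3·OEt2 in CH2Cl2 at −78 °C (pinacol-type ring contraction) should give 1-[(1S,3S)-3-[(tert-butyldimethylsilyl)oxy]-1,2,2-trimethylcyclopentyl]ethan-1-one F5.
- LiN(iPr)2 and ClP(O)(OEt)2, then more LiN(iPr)2 (enol phosphate elimination), should convert the methyl ketone into the alkyne, coming back to the route at 8.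

Further compounds
F1 | step 5 | (3S)-3-[(tert-butyldimethylsilyl)oxy]-2,2,6-trimethylcyclohexan-1-one (C6 epimers) | CC1(C)[C@@H](O[Si](C)(C)C(C)(C)C)CCC(C)C1=O
F2 | step 5 | (5S)-5-[(tert-butyldimethylsilyl)oxy]-2,6,6-trimethylcyclohex-1-en-1-yl trifluoromethanesulfonate | CC1(C)[C@@H](O[Si](C)(C)C(C)(C)C)CCC(C)=C1OS(=O)(=O)C(F)(F)F
F3 | step 5 | tert-butyldimethyl{[(1S)-2,2,3,4-tetramethylcyclohex-3-en-1-yl]oxy}silane | CC1(C)[C@@H](O[Si](C)(C)C(C)(C)C)CCC(C)=C1C
F4 | step 5 | tert-butyldimethyl{[1,2,2,6-tetramethyl-7-oxabicyclo[4.1.0]heptan-3-yl]oxy}silane (oxirane trans to OTBS) | CC1(C)[C@@H](O[Si](C)(C)C(C)(C)C)CC[C@]2(C)O[C@]12C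
F5 | step 5 | 1-[(1S,3S)-3-[(tert-butyldimethylsilyl)oxy]-1,2,2-trimethylcyclopentyl]ethan-1-one | CC1(C)[C@@H](O[Si](C)(C)C(C)(C)C)CC[C@]1(C)C(C)=O
F6 | step 17 | bis(trifluoromethanesulfonate) of diol 27 | CC1(C)[C@@H](OS(=O)(=O)C(F)(F)F)CC[C@]1(C)/C(I)=C/[C@]2(OC(=O)C3)C(C)=CC[C@@H](OS(=O)(=O)C(F)(F)F)[C@]23C
F7 | step 18 | lactol from 28 | CC1(C)[C@H](Br)CC[C@]1(C)/C(I)=C/[C@]2(OC(O)C3)C(C)=CC[C@H](Br)[C@]23C
F8 | step 18 | C2 allylic alcohol of the hydroxy diene (8-bromo-3-(3-bromo-1,2,2-trimethylcyclopentyl)-5,8a-dimethyl-1,2,7,8-tetrahydronaphthalene-2,4a-diol) | CC1(C)[C@H](Br)CC[C@]1(C)C1=C[C@]2(O)C(C)=CC[C@H](Br)[C@@]2(C)CC1O
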